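**Assumption:** the SMILES has no stereodescriptors and the molecule has no stereocentres. The only possible stereo-element is the hindered biaryl axis, which is undefined in the SMILES, so the route delivers the compound as drawn without controlling or resolving the axis.

Ring labels: A = the O-linked galloyl ring, B = the central fully substituted ring, C = the terminal biaryl ring.

## Retrosynthetic overview

1. The target is released by global hydrogenolysis of its undecabenzyl derivative (8 benzyl ethers, 3 benzyl esters), which avoids the acid and heat that would lactonise the free acid.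
2. The last fragment union is an Ullmann diaryl-ether coupling between the ring A phenol and the bromide of the ring B–C biaryl.
3. The B–C biaryl bond comes from a Negishi coupling of the ring C arylzinc with the C–I bond of a ring B 2-bromo-6-iodogallate.
4. Ring A is made from p-cresol (via syringaldehyde, gallic acid and partial benzylation). Rings B and C are made from 4-bromophenol (diiodination, Cu-catalysed benzyloxylation, Pd alkoxycarbonylation, halogenation).
5. No ring is constructed: all three benzene rings come intact from the starting materials. Bond order is B–C biaryl first, then the A–O–B ether.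

## Route

### Ring A line (from p-cresol)

**Step 1**
Reactants: 1, p-cresol (4-methylphenol)
Product: 2, 3,5-dibromo-4-hydroxybenzaldehyde
Conditions: Br2 (4.1 eq), o-dichlorobenzene, 35 °C then 155 °C; then H2O, 100 °C
Reagents that add atoms: bromine, BrBr; water, O
Why: Electrophilic bromination at both positions ortho to OH, then radical benzylic dibromination and hydrolysis of the benzal bromide, gives the aldehyde in one pot.

**Step 2**
Reactants: 2, 3,5-dibromo-4-hydroxybenzaldehyde
Product: 3, syringaldehyde (4-hydroxy-3,5-dimethoxybenzaldehyde)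
Conditions: NaOMe (5 eq), CuCl (cat.), DMF/MeOH, 115 °C
Reagents that add atoms: sodium methoxide, [Na+].[O-]C
Why: Cu(I)-catalysed Ullmann-type methoxylation of both aryl bromides; the phenolate-conjugated aldehyde is inert to methoxide.

**Step 3**
Reactants: 3, syringaldehyde
Product: 4, syringic acid (4-hydroxy-3,5-dimethoxybenzoic acid)
Conditions: Ag2O, aq. NaOH, 55–60 °C; then HCl
Reagents that add atoms: hydroxide/water as the oxygen source, [Na+].[OH-] (Ag2O, [Ag]O[Ag], is the oxidant)
Why: Silver(I) oxide oxidation of an aryl aldehyde to the carboxylate tolerates the free electron-rich phenol, which chlorite-type oxidants would attack.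

**Step 4**
Reactants: 4, syringic acid
Product: 5, gallic acid (3,4,5-trihydroxybenzoic acid)
Conditions: BBr3 (5 eq), CH2Cl2, −78 °C → rt; H2O (under Ar)
Reagents that add atoms: none
Why: Lewis-acid cleavage of the two aryl methyl ethers at low temperature avoids decarboxylation of the product.

**Step 5**
Reactants: 5, gallic acid
Product: 6, benzyl gallate (benzyl 3,4,5-trihydroxybenzoate)
Conditions: BnBr (1.0 eq), KHCO3 (1.1 eq), DMF, rt, Ar
Reagents that add atoms: benzyl bromide, BrCc1ccccc1
Why: Bicarbonate deprotonates only the carboxylic acid, so SN2 alkylation gives the ester and leaves the three phenols free.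

**Step 6**
Reactants: 6, benzyl gallate
Product: 7, benzyl 3,4-bis(benzyloxy)-5-hydroxybenzoate (ring A phenol)
Conditions: BnBr (2.0 eq), K2CO3 (2.2 eq), DMF, 0 °C → rt, Ar; chromatography
Reagents that add atoms: benzyl bromide, BrCc1ccccc1
Why: Williamson etherification takes the most acidic 4-OH (para to the ester) first and then one of the two equivalent meta OH groups, so only the mono- and tri-benzylated by-products need to be separated.

### Ring B / ring C line (from 4-bromophenol)

**Step 7**
Reactants: 8, 4-bromophenol
Product: 9, 4-bromo-2,6-diiodophenol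
Conditions: I2 (2.1 eq), 30% H2O2, H2O, 50 °C
Reagents that add atoms: iodine, II
Why: Oxidative electrophilic iodination occupies both free positions ortho to OH; the para position is blocked by Br.

**Step 8**
Reactants: 9, 4-bromo-2,6-diiodophenol
Product: 10, 2-(benzyloxy)-5-bromo-1,3-diiodobenzene
Conditions: BnBr, K2CO3, DMF, 60 °C
Reagents that add atoms: benzyl bromide, BrCc1ccccc1
Why: Williamson O-benzylation of the acidic, hindered phenol.

**Step 9**
Reactants: 10, 2-(benzyloxy)-5-bromo-1,3-diiodobenzene
Product: 11, 1,2,3-tris(benzyloxy)-5-bromobenzene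
Conditions: BnOH (6 eq), CuI (20 mol %), 3,4,7,8-Me4-phenanthroline (40 mol %), Cs2CO3 (4 eq), toluene, 90 °C
Reagents that add atoms: benzyl alcohol, OCc1ccccc1
Why: Cu-catalysed Ullmann-type C–O coupling of aryl iodides with a primary alcohol; at 90 °C the C–I bonds react much faster than C–Br, so the bromide is kept as a latent carboxyl.

**Step 10**
Reactants: 11, 1,2,3-tris(benzyloxy)-5-bromobenzene
Product: 12, benzyl 3,4,5-tris(benzyloxy)benzoate
Conditions: CO (1 atm), BnOH (3 eq), Pd(OAc)2 (3 mol %), Xantphos (6 mol %), Et3N, toluene, 90 °C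
Reagents that add atoms: carbon monoxide, [C-]#[O+]; benzyl alcohol, OCc1ccccc1
Why: Pd-catalysed alkoxycarbonylation of the unhindered aryl bromide gives the benzyl ester directly under conditions to which benzyl ethers are inert.

**Step 11**
Reactants: 12, benzyl 3,4,5-tris(benzyloxy)benzoate
Product: 13, benzyl 3,4,5-tris(benzyloxy)-2-iodobenzoate (ring C)
Conditions: I2 (1.1 eq), CF3CO2Ag (1.1 eq), CHCl3, 0 °C → rt, dark
Reagents that add atoms: iodine, II
Why: Electrophilic aromatic iodination at one of the two equivalent positions ortho/para to benzyloxy groups; the monosubstituted benzyl rings are far less activated.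

**Step 12**
Reactants: 12, benzyl 3,4,5-tris(benzyloxy)benzoate
Product: 14, benzyl 3,4,5-tris(benzyloxy)-2-bromobenzoate
Conditions: NBS (1.05 eq), MeCN, rt, dark
Reagents that add atoms: N-bromosuccinimide, O=C1CCC(=O)N1Br
Why: Polar electrophilic bromination of the activated trialkoxy ring; darkness and a polar solvent suppress radical benzylic bromination.

**Step 13**
Reactants: 14, benzyl 3,4,5-tris(benzyloxy)-2-bromobenzoate
Product: 15, benzyl 3,4,5-tris(benzyloxy)-2-bromo-6-iodobenzoate (ring B)
Conditions: I2 (1.3 eq), CF3CO2Ag (1.3 eq), CHCl3, rt → 40 °C, dark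
Reagents that add atoms: iodine, II
Why: Electrophilic iodination at the only remaining C–H of the gallate ring gives two halogens of different reactivity on either side of the ester.

### Fragment unions and deprotection

**Step 14**
Reactants: 13, benzyl 3,4,5-tris(benzyloxy)-2-iodobenzoate; 15, benzyl 3,4,5-tris(benzyloxy)-2-bromo-6-iodobenzoate
Product: 16, dibenzyl 3-bromo-4,4',5,5',6,6'-hexakis(benzyloxy)-[1,1'-biphenyl]-2,2'-dicarboxylate (racemic about the axis)
Conditions: 13, iPrMgCl·LiCl, THF, −40 °C; ZnCl2, −40 °C → rt; then 15 (1.0 eq), Pd2(dba)3 (2.5 mol %), RuPhos (10 mol %), THF/NMP, 60 °C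
Reagents that add atoms: none
Why: I/Mg exchange next to the ester and transmetalation to zinc give an ester-tolerant arylzinc, which undergoes Negishi coupling selectively at the C–I bond of 15 with a bulky biarylphosphine catalyst suited to tetra-ortho-substituted biaryls; the C–Br bond is retained.

**Step 15**
Reactants: 16, the biaryl bromide; 7, benzyl 3,4-bis(benzyloxy)-5-hydroxybenzoate
Product: 17, dibenzyl 4,4',5,5',6,6'-hexakis(benzyloxy)-3-[2,3-bis(benzyloxy)-5-(benzyloxycarbonyl)phenoxy]-[1,1'-biphenyl]-2,2'-dicarboxylate (undecabenzyl sanguisorbate)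
Conditions: 7 (1.5 eq), CuI (30 mol %), picolinic acid (60 mol %), K3PO4, DMSO, 100 °C
Reagents that add atoms: none
Why: Ullmann diaryl-ether coupling at a bromide ortho to an ester (the classical activating arrangement for Cu-mediated C–O coupling); benzyl ethers and the hindered benzyl esters survive anhydrous phosphate.

**Step 16**
Reactants: 17, undecabenzyl sanguisorbate
Product: 18, sanguisorbic acid
Conditions: H2 (1 atm), 10% Pd/C, THF/MeOH, rt; filter under Ar, concentrate below 30 °C, lyophilise
Reagents that add atoms: none
Why: Neutral room-temperature hydrogenolysis removes all eleven benzyl groups without touching the diaryl ether or biaryl, and avoids the acid and heat that drive lactonisation to the ellagic-type dilactone.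

## Compound list

1 | p-cresol | Cc1ccc(O)cc1 | starting material
2 | 3,5-dibromo-4-hydroxybenzaldehyde | O=Cc1cc(Br)c(O)c(Br)c1 | intermediate
3 | syringaldehyde | COc1cc(C=O)cc(OC)c1O | intermediate
4 | syringic acid | COc1cc(C(=O)O)cc(OC)c1O | intermediate
5 | gallic acid | O=C(O)c1cc(O)c(O)c(O)c1 | intermediate
6 | benzyl gallate | O=C(OCc1ccccc1)c1cc(O)c(O)c(O)c1 | intermediate
7 | benzyl 3,4-bis(benzyloxy)-5-hydroxybenzoate | O=C(OCc1ccccc1)c1cc(O)c(OCc2ccccc2)c(OCc2ccccc2)c1 | intermediate
8 | 4-bromophenol | Oc1ccc(Br)cc1 | starting material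
9 | 4-bromo-2,6-diiodophenol | Oc1c(I)cc(Br)cc1I | intermediate
10 | 2-(benzyloxy)-5-bromo-1,3-diiodobenzene | Brc1cc(I)c(OCc2ccccc2)c(I)c1 | intermediate
11 | 1,2,3-tris(benzyloxy)-5-bromobenzene | Brc1cc(OCc2ccccc2)c(OCc2ccccc2)c(OCc2ccccc2)c1 | intermediate
12 | benzyl 3,4,5-tris(benzyloxy)benzoate | O=C(OCc1ccccc1)c1cc(OCc2ccccc2)c(OCc2ccccc2)c(OCc2ccccc2)c1 | intermediate
13 | benzyl 3,4,5-tris(benzyloxy)-2-iodobenzoate | O=C(OCc1ccccc1)c1cc(OCc2ccccc2)c(OCc2ccccc2)c(OCc2ccccc2)c1I | intermediate
14 | benzyl 3,4,5-tris(benzyloxy)-2-bromobenzoate | O=C(OCc1ccccc1)c1cc(OCc2ccccc2)c(OCc2ccccc2)c(OCc2ccccc2)c1Br | intermediate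
15 | benzyl 3,4,5-tris(benzyloxy)-2-bromo-6-iodobenzoate | O=C(OCc1ccccc1)c1c(Br)c(OCc2ccccc2)c(OCc2ccccc2)c(OCc2ccccc2)c1I | intermediate
16 | dibenzyl 3-bromo-4,4',5,5',6,6'-hexakis(benzyloxy)-[1,1'-biphenyl]-2,2'-dicarboxylate | O=C(OCc1ccccc1)c1c(Br)c(OCc2ccccc2)c(OCc2ccccc2)c(OCc2ccccc2)c1-c1c(C(=O)OCc2ccccc2)cc(OCc2ccccc2)c(OCc2ccccc2)c1OCc1ccccc1 | intermediate
17 | undecabenzyl sanguisorbate | O=C(OCc1ccccc1)c1cc(OCc2ccccc2)c(OCc2ccccc2)c(Oc2c(OCc3ccccc3)c(OCc3ccccc3)c(OCc3ccccc3)c(-c3c(C(=O)OCc4ccccc4)cc(OCc4ccccc4)c(OCc4ccccc4)c3OCc3ccccc3)c2C(=O)OCc2ccccc2)c1 | intermediate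
18 | sanguisorbic acid | O=C(O)c1cc(O)c(O)c(Oc2c(O)c(O)c(O)c(-c3c(C(=O)O)cc(O)c(O)c3O)c2C(=O)O)c1 | target

## Summary

**Total step count:** 16

**Longest linear sequence:** 9 steps (8 → 9 → 10 → 11 → 12 → 14 → 15 → 16 → 17 → 18, i.e. steps 7, 8, 9, 10, 12, 13, 14, 15, 16). The ring A line is 8 steps to the target.

**Three steps most likely to fail, with fallbacks:**

- **Step 14 (tetra-ortho-substituted Negishi biaryl coupling).** Fallback: build the biaryl by classical Cu-mediated Ullmann homocoupling of iodide 13 to the symmetric dibenzyl hexakis(benzyloxy)diphenate, then mono-brominate one ring (NBS, with recycling of unreacted and dibrominated material) to reach 16.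
- **Step 15 (Ullmann ether formation at a fully substituted, doubly flanked bromide).** Fallback: invert the order of unions. Couple phenol 7 with the more reactive C–I bond of 15 before the biaryl exists, then attach ring C by Negishi coupling at the remaining C–Br bond.
- **Step 9 (double Cu-catalysed benzyloxylation next to a benzyloxy group, with I-over-Br selectivity).** Fallback: drop the C–O coupling/carbonylation sequence and make 12 by exhaustive benzylation of gallic acid 5 (BnBr, K2CO3, DMF) from the p-cresol line.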